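**Retrosynthetic overview**

- The C5 enal is unveiled last by cross-metathesis of a 5-(E)-propenyl dihydrobenzofuran with crotonaldehyde.
- The dihydrofuran ring is the only ring made (both benzene rings are bought). It is closed in one flask by a [4+1] annulation: C2–C3 bond first, then O1–C2. The partners are an o-quinone methide (ring A, C3 and C9, isovalerate already in place) and a chiral benzylsulfonium ylide (ring B and C2). The ylide is a benzylic carbanion, the polarity-reversed form of the vanillyl electrophile, so two otherwise electrophilic carbons are joined and both stereocentres are set here.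
- The o-quinone methide comes from a 2-(1-tosylalkyl)phenol, made by ortho-hydroxyalkylation of (E)-isoeugenol with 2-oxoethyl 3-methylbutanoate (ozonolysis of allyl isovalerate).
- The ylide comes from a sulfonium salt built from vanillyl alcohol (acetyl bromide) and isothiocineole.

Assumption 1: the (1S,4S,5S) sulfide is taken to expose the ylide face that leads to 2R (its mirror image being the one that gives (R,R)-stilbene oxide with benzaldehyde); if a calibration run shows the opposite sense, the (1R,4R,5R) sulfide from (R)-limonene is used and nothing else changes.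

Assumption 2: isoeugenol is drawn as its (E)-isomer; Z-containing technical material serves equally, because the propenyl geometry is erased in step 7.

**Route**

Step 1
Reactants: 1 allyl 3-methylbutanoate
Product: 2 2-oxoethyl 3-methylbutanoate
Conditions: O3, CH2Cl2, −78 °C; then Me2S, −78 °C → rt; distil (removes CH2O)
Reagents that add atoms: ozone, [O-][O+]=O
Why: Ozonolysis with reductive work-up cleaves the terminal alkene to the aldehyde without touching the ester, and no stereocentre is formed.

Step 2
Reactants: 2 2-oxoethyl 3-methylbutanoate; 3 (E)-isoeugenol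
Product: 4 rac-2-hydroxy-2-[2-hydroxy-3-methoxy-5-[(E)-prop-1-enyl]phenyl]ethyl 3-methylbutanoate
Conditions: 3, EtMgBr (1.0 equiv), Et2O, 0 °C; solvent exchange to CH2Cl2; 2 (1.2 equiv), 0 °C → rt, 16 h; then H2O
Reagents that add atoms: none
Why: Casiraghi-type ortho-specific hydroxyalkylation, in which the bromomagnesium phenoxide delivers the Mg-bound aldehyde through a six-membered chelate to the only free ortho carbon (para is blocked by the propenyl group); the carbinol centre forms racemic, which does not matter because it is planarised in step 6.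

Step 3
Reactants: 4 rac-2-hydroxy-2-[2-hydroxy-3-methoxy-5-[(E)-prop-1-enyl]phenyl]ethyl 3-methylbutanoate
Product: 5 rac-2-[2-hydroxy-3-methoxy-5-[(E)-prop-1-enyl]phenyl]-2-(4-methylphenyl)sulfonylethyl 3-methylbutanoate
Conditions: 4-MeC6H4SO2H (1.5 equiv), CH2Cl2, rt, 12 h
Reagents that add atoms: 4-methylbenzenesulfinic acid, Cc1ccc(cc1)S(O)=O
Why: Acid-promoted ionisation of the ortho-hydroxybenzylic alcohol (via the o-quinone methide or benzylic cation) and S-attack of the sulfinate gives the bench-stable 2-(1-tosylalkyl)phenol, the standard base-triggered o-quinone methide precursor, while the weak sulfinic acid leaves the propenyl group and the ester alone.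

Step 4
Reactants: 6 vanillyl alcohol
Product: 7 4-(bromomethyl)-2-methoxyphenyl acetate
Conditions: AcBr (3 equiv), CH2Cl2, 0 °C → rt, 2 h
Reagents that add atoms: acetyl bromide, CC(=O)Br
Why: Acetyl bromide acetylates the phenol and converts the electron-rich benzylic alcohol into the bromide in one operation (the acetyl bromide reaction of lignin chemistry), which masks the phenol so that the later ylide cannot collapse to a p-quinone methide.

Step 5
Reactants: 7 4-(bromomethyl)-2-methoxyphenyl acetate; 8 (1S,4S,5S)-4,7,7-trimethyl-6-thiabicyclo[3.2.1]octane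
Product: 9 (1S,4S,5S)-6-[(4-acetoxy-3-methoxyphenyl)methyl]-4,7,7-trimethyl-6-thiabicyclo[3.2.1]octan-6-ium tetrafluoroborate
Conditions: 8 (1.1 equiv), NaBF4 (5 equiv), CH2Cl2/H2O, rt, 24 h
Reagents that add atoms: sodium tetrafluoroborate, [Na+].F[B-](F)(F)F
Why: SN2 S-alkylation of the bicyclic sulfide by the benzylic bromide with counter-ion exchange in a two-phase system, the alkylation taking the less hindered sulfur lone pair to give one sulfonium diastereomer and leaving the carbon stereocentres untouched.

Step 6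
Reactants: 5 rac-2-[2-hydroxy-3-methoxy-5-[(E)-prop-1-enyl]phenyl]-2-(4-methylphenyl)sulfonylethyl 3-methylbutanoate; 9 (1S,4S,5S)-6-[(4-acetoxy-3-methoxyphenyl)methyl]-4,7,7-trimethyl-6-thiabicyclo[3.2.1]octan-6-ium tetrafluoroborate
Product: 14 [(2R,3S)-2-(4-hydroxy-3-methoxyphenyl)-7-methoxy-5-[(E)-prop-1-enyl]-2,3-dihydro-1-benzofuran-3-yl]methyl 3-methylbutanoate, via o-quinone methide 10 (not isolated), via sulfonium ylide 11 (not isolated), via betaine 12 (not isolated), via aryl acetate 13 (not isolated)
Conditions: 5 (1.0 equiv), 9 (1.3 equiv), Cs2CO3 (3 equiv), CH2Cl2, −20 °C → rt, 12 h; then pyrrolidine (3 equiv), rt, 1 h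
Reagents that add atoms: none
Why: Proposed new method: Cs2CO3 turns sulfone 5 into o-quinone methide 10 (phenoxide E1cB loss of sulfinate) and salt 9 into ylide 11, a benzylic carbanion that is the polarity-reversed form of electrophile 7, so that the C2–C3 bond joins two carbons that are both electrophilic in their parent forms (conjugate addition driven by re-aromatisation, giving betaine 12), after which the phenoxide displaces the sulfonium group in a 5-exo-tet SN2 step with inversion at C2 to close the dihydrofuran ring; C2 is set by the one exposed face of the conformationally locked bicyclic ylide and C3 by the transoid approach that leads to the 2,3-trans ring, the closest known reaction types being the trans-selective sulfur-ylide [4+1] annulation of in situ o-quinone methides (known in racemic form and with acyl-stabilised ylides) and the isothiocineole-mediated asymmetric epoxidation and aziridination with benzylsulfonium ylides, while the closing pyrrolidine addition is a routine chemoselective aminolysis of the aryl acetate next to the alkyl ester.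

Step 7
Reactants: 14 [(2R,3S)-2-(4-hydroxy-3-methoxyphenyl)-7-methoxy-5-[(E)-prop-1-enyl]-2,3-dihydro-1-benzofuran-3-yl]methyl 3-methylbutanoate; 15 (E)-but-2-enal
Product: 16 [(2R,3S)-2-(4-hydroxy-3-methoxyphenyl)-7-methoxy-5-[(E)-3-oxoprop-1-enyl]-2,3-dihydro-1-benzofuran-3-yl]methyl 3-methylbutanoate
Conditions: 15 (10 equiv), second-generation Hoveyda–Grubbs catalyst (H2IMes)Cl2Ru(=CH-C6H4-2-OiPr) (5 mol %), CH2Cl2, 40 °C, 12 h
Reagents that add atoms: none
Why: Olefin cross-metathesis of the electron-rich 1-propenylarene with excess crotonaldehyde swaps the ethylidene end for a formylmethylidene unit and gives the (E)-enal under thermodynamic control, and the neutral conditions leave the free phenol, the ester and both stereocentres untouched.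

**Compound list**

1 | allyl 3-methylbutanoate (allyl isovalerate) | C=CCOC(=O)CC(C)C | starting material
2 | 2-oxoethyl 3-methylbutanoate | O=CCOC(=O)CC(C)C | intermediate
3 | (E)-isoeugenol, 2-methoxy-4-[(E)-prop-1-enyl]phenol | C/C=C/c1ccc(O)c(OC)c1 | starting material
4 | rac-2-hydroxy-2-[2-hydroxy-3-methoxy-5-[(E)-prop-1-enyl]phenyl]ethyl 3-methylbutanoate | C/C=C/c1cc(OC)c(O)c(c1)C(O)COC(=O)CC(C)C | intermediate
5 | rac-2-[2-hydroxy-3-methoxy-5-[(E)-prop-1-enyl]phenyl]-2-(4-methylphenyl)sulfonylethyl 3-methylbutanoate | C/C=C/c1cc(OC)c(O)c(c1)C(COC(=O)CC(C)C)S(=O)(=O)c1ccc(C)cc1 | intermediate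
6 | vanillyl alcohol, 4-(hydroxymethyl)-2-methoxyphenol | COc1cc(CO)ccc1O | starting material
7 | 4-(bromomethyl)-2-methoxyphenyl acetate | COc1cc(CBr)ccc1OC(C)=O | intermediate
8 | (1S,4S,5S)-4,7,7-trimethyl-6-thiabicyclo[3.2.1]octane (isothiocineole of the (S)-limonene series; recovered after step 6) | C[C@H]1CC[C@H]2C[C@@H]1SC2(C)C | starting material
9 | (1S,4S,5S)-6-[(4-acetoxy-3-methoxyphenyl)methyl]-4,7,7-trimethyl-6-thiabicyclo[3.2.1]octan-6-ium tetrafluoroborate (one diastereomer at sulfur, sulfur configuration not encoded) | C[C@H]1CC[C@H]2C[C@@H]1[S+](Cc3ccc(OC(C)=O)c(OC)c3)C2(C)C.F[B-](F)(F)F | intermediate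
10 | o-quinone methide: 2-methoxy-6-[2-(3-methylbutanoyloxy)ethylidene]-4-[(E)-prop-1-enyl]cyclohexa-2,4-dien-1-one (exocyclic geometry not defined) | C/C=C/C1=CC(=CCOC(=O)CC(C)C)C(=O)C(OC)=C1 | intermediate
11 | sulfonium ylide: (4-acetoxy-3-methoxyphenyl)[(1S,4S,5S)-4,7,7-trimethyl-6-thiabicyclo[3.2.1]octan-6-ium-6-yl]methanide | C[C@H]1CC[C@H]2C[C@@H]1[S+]([CH-]c3ccc(OC(C)=O)c(OC)c3)C2(C)C | intermediate
12 | betaine: 2-[(1S,2S)-1-(4-acetoxy-3-methoxyphenyl)-3-(3-methylbutanoyloxy)-1-[(1S,4S,5S)-4,7,7-trimethyl-6-thiabicyclo[3.2.1]octan-6-ium-6-yl]propan-2-yl]-6-methoxy-4-[(E)-prop-1-enyl]phenolate | C[C@H]1CC[C@H]2C[C@@H]1[S+]([C@H](c3ccc(OC(C)=O)c(OC)c3)[C@H](COC(=O)CC(C)C)c3cc(/C=C/C)cc(OC)c3[O-])C2(C)C | intermediate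
13 | 2-methoxy-4-[(2R,3S)-7-methoxy-3-[(3-methylbutanoyloxy)methyl]-5-[(E)-prop-1-enyl]-2,3-dihydro-1-benzofuran-2-yl]phenyl acetate | COc1cc([C@@H]2Oc3c(OC)cc(/C=C/C)cc3[C@H]2COC(=O)CC(C)C)ccc1OC(C)=O | intermediate
14 | [(2R,3S)-2-(4-hydroxy-3-methoxyphenyl)-7-methoxy-5-[(E)-prop-1-enyl]-2,3-dihydro-1-benzofuran-3-yl]methyl 3-methylbutanoate | COc1cc([C@@H]2Oc3c(OC)cc(/C=C/C)cc3[C@H]2COC(=O)CC(C)C)ccc1O | intermediate
15 | (E)-but-2-enal (crotonaldehyde) | C/C=C/C=O | starting material
16 | [(2R,3S)-2-(4-hydroxy-3-methoxyphenyl)-7-methoxy-5-[(E)-3-oxoprop-1-enyl]-2,3-dihydro-1-benzofuran-3-yl]methyl 3-methylbutanoate (CNP0272976.1) | COc1cc([C@@H]2Oc3c(OC)cc(/C=C/C=O)cc3[C@H]2COC(=O)CC(C)C)ccc1O | target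

**Step count**

Total: 7 steps. Longest linear sequence: 5 steps (1 → 2 → 3 → 6 → 7).

**Steps most likely to fail, with fallbacks**

Step 6 is the riskiest. The pairing of a chiral semi-stabilised ylide with an alkyl-substituted o-quinone methide is untested, so er and dr may fall short, and 10 can tautomerise to a 2-vinylphenol before it is trapped. Any 2,3-cis isomer must be removed, not epimerised at C2, because C2 epimerisation would give the enantiomer of the wanted trans compound. The fallback sets out from 5 and 7 and comes back at 14, and it no longer asks the annulation for absolute stereocontrol. Bromide 7 is quaternised with tetrahydrothiophene to 1-[(4-acetoxy-3-methoxyphenyl)methyl]thiolan-1-ium bromide F1. With Cs2CO3 this gives the small, more nucleophilic (4-acetoxy-3-methoxyphenyl)(thiolan-1-ium-1-yl)methanide F2, which traps 10 faster. The trans annulation product is then formed as 13 together with its mirror image, 2-methoxy-4-[(2S,3R)-7-methoxy-3-[(3-methylbutanoyloxy)methyl]-5-[(E)-prop-1-enyl]-2,3-dihydro-1-benzofuran-2-yl]phenyl acetate F3. Pyrrolidine frees the phenols, giving 14 and [(2S,3R)-2-(4-hydroxy-3-methoxyphenyl)-7-methoxy-5-[(E)-prop-1-enyl]-2,3-dihydro-1-benzofuran-3-yl]methyl 3-methylbutanoate F4. Preparative chromatography on a chiral stationary phase then delivers 14.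

Step 2 is next. Aldehyde 2 is prone to hydration and oligomerisation. The magnesium alkoxide of 4 can shift the isovalerate to the benzylic oxygen or lose it through a premature o-quinone methide. The fallback sets out from 2 and 3 and comes back at 5, by-passing free 4. Phenol 3, aldehyde 2 and PhB(OH)2 are condensed (cat. EtCO2H, toluene, reflux with water removal) to the boron-templated ortho-adduct [8-methoxy-2-phenyl-6-[(E)-prop-1-enyl]-4H-1,3,2-benzodioxaborinin-4-yl]methyl 3-methylbutanoate F5. Both oxygens are tied up in F5, so no acyl shift is possible. Treating F5 with 4-MeC6H4SO2H opens the benzylic C–O bond and gives sulfone 5 after aqueous work-up.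

Step 3 is third. The acid needed to ionise 4 may dimerise the para-propenylphenol or cost the isovalerate. The fallback sets out from 4 and comes back at 14, making the o-quinone methide without acid. Boc2O (1.05 equiv, cat. DMAP, CH2Cl2, 0 °C) acylates only the phenol and gives 2-[1-hydroxy-2-(3-methylbutanoyloxy)ethyl]-6-methoxy-4-[(E)-prop-1-enyl]phenyl tert-butyl carbonate F6. Under the Cs2CO3 conditions of step 6, with 9 present, the Boc group moves to the benzylic oxygen to give 2-(tert-butoxycarbonyloxy)-2-[2-hydroxy-3-methoxy-5-[(E)-prop-1-enyl]phenyl]ethyl 3-methylbutanoate F7. Its phenoxide expels tert-butyl carbonate to form 10, which is annulated and deacetylated as before to 14.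

**Further compounds**

F1 | step 6 | 1-[(4-acetoxy-3-methoxyphenyl)methyl]thiolan-1-ium bromide | COc1cc(C[S+]2CCCC2)ccc1OC(C)=O.[Br-]
F2 | step 6 | (4-acetoxy-3-methoxyphenyl)(thiolan-1-ium-1-yl)methanide | COc1cc([CH-][S+]2CCCC2)ccc1OC(C)=O
F3 | step 6 | 2-methoxy-4-[(2S,3R)-7-methoxy-3-[(3-methylbutanoyloxy)methyl]-5-[(E)-prop-1-enyl]-2,3-dihydro-1-benzofuran-2-yl]phenyl acetate | COc1cc([C@H]2Oc3c(OC)cc(/C=C/C)cc3[C@@H]2COC(=O)CC(C)C)ccc1OC(C)=O
F4 | step 6 | [(2S,3R)-2-(4-hydroxy-3-methoxyphenyl)-7-methoxy-5-[(E)-prop-1-enyl]-2,3-dihydro-1-benzofuran-3-yl]methyl 3-methylbutanoate | COc1cc([C@H]2Oc3c(OC)cc(/C=C/C)cc3[C@@H]2COC(=O)CC(C)C)ccc1O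
F5 | step 2 | rac-[8-methoxy-2-phenyl-6-[(E)-prop-1-enyl]-4H-1,3,2-benzodioxaborinin-4-yl]methyl 3-methylbutanoate | C/C=C/c1cc(OC)c2OB(c3ccccc3)OC(COC(=O)CC(C)C)c2c1
F6 | step 3 | rac-2-[1-hydroxy-2-(3-methylbutanoyloxy)ethyl]-6-methoxy-4-[(E)-prop-1-enyl]phenyl tert-butyl carbonate | C/C=C/c1cc(OC)c(OC(=O)OC(C)(C)C)c(c1)C(O)COC(=O)CC(C)C
F7 | step 3 | rac-2-(tert-butoxycarbonyloxy)-2-[2-hydroxy-3-methoxy-5-[(E)-prop-1-enyl]phenyl]ethyl 3-methylbutanoate | C/C=C/c1cc(OC)c(O)c(c1)C(OC(=O)OC(C)(C)C)COC(=O)CC(C)C
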